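The oxolane ring is traced back to a γ-alkoxybutenolide: ring carbons C8 and C8', trans to each other and each flanked by an OCH2 carbon (C9, C9'), are the β and α carbons of (5R)-5-menthyloxyfuran-2(5H)-one, whose acetal and carbonyl carbons are later reduced to C9 and C9'. In one flask the lithiated dithiane of O-silylated syringaldehyde (C7 as a masked acyl anion) adds to C8 and the resulting enolate is benzylated at C8' by O-silylated vanillyl bromide, creating C7–C8, C8'–C7' and both ring stereocentres under control of the acetal carbon. C7 is set afterwards by reagent-controlled reduction of the unmasked aryl ketone.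

Key step: step 8

Remark on numbering: lignan locants are used (C7 carbinol carbon; C8 and C9 the ring CH and OCH2 on the syringyl side; C7', C8', C9' the benzylic CH2, ring CH and OCH2 on the guaiacyl side); the target is (7S,8R,8'R).
Remark on the auxiliary: the (5R) acetal from (−)-menthol is the correct series, since anti addition and anti alkylation lead to (3R,4R,5R)-15, which maps onto 8R,8'R; no structure needed correction.
Remark on protection: both phenols are carried as tert-butyldimethylsilyl ethers (TBSO = tert-butyldimethylsilyloxy) and are removed together by fluoride; benzyl ethers are avoided because hydrogenolysis would endanger the C7 benzylic carbinol.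

Step 1
Reactants: 1 furfural
Product: 3 racemic 5-hydroxyfuran-2(5H)-one, via furfural endoperoxide 2 (not isolated)
Conditions: O2, rose bengal (cat.), MeOH, visible light, 20 °C
Reagents that add atoms: dioxygen, O=O
Why: Dye-sensitised photooxygenation, in which singlet oxygen adds [4+2] across C2 and C5 of the furan and methanol then cleaves the endoperoxide with loss of the formyl carbon as methyl formate, leaving a lactol with no defined stereocentre.

Step 2
Reactants: 3 5-hydroxyfuran-2(5H)-one; 4 (−)-menthol
Product: 5 (5R)-5-[(1R,2S,5R)-menthyloxy]furan-2(5H)-one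
Conditions: camphorsulfonic acid (cat.), toluene, reflux, Dean–Stark; crystallise from hexane, −20 °C; re-equilibrate the mother liquor with acid and recrystallise
Reagents that add atoms: none
Why: Acid-catalysed acetalisation of the lactol, in which the two C5 epimers interconvert through the ring oxocarbenium ion, so that crystallisation should deliver the less soluble (5R) acetal and the acetal stereocentre is set by crystallisation-driven diastereomer selection with the menthyl group as the chiral element.

Step 3
Reactants: 6 syringaldehyde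
Product: 7 4-(TBSO)-3,5-dimethoxybenzaldehyde
Conditions: TBSCl, imidazole, DMF, 20 °C
Reagents that add atoms: tert-butyldimethylsilyl chloride, CC(C)(C)[Si](C)(C)Cl
Why: Imidazole-mediated O-silylation of a phenol, which leaves the aldehyde untouched.

Step 4
Reactants: 7 4-(TBSO)-3,5-dimethoxybenzaldehyde
Product: 8 2-[4-(TBSO)-3,5-dimethoxyphenyl]-1,3-dithiane
Conditions: HS(CH2)3SH, BF3·OEt2 (0.2 equiv), CH2Cl2, 0 °C
Reagents that add atoms: propane-1,3-dithiol, SCCCS
Why: Lewis-acid-catalysed dithioacetalisation of an aryl aldehyde, under which the aryl silyl ether is stable at 0 °C.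

Step 5
Reactants: 9 vanillin
Product: 10 4-(TBSO)-3-methoxybenzaldehyde
Conditions: TBSCl, imidazole, DMF, 20 °C
Reagents that add atoms: tert-butyldimethylsilyl chloride, CC(C)(C)[Si](C)(C)Cl
Why: Imidazole-mediated O-silylation of a phenol, as in step 3.

Step 6
Reactants: 10 4-(TBSO)-3-methoxybenzaldehyde
Product: 11 [4-(TBSO)-3-methoxyphenyl]methanol
Conditions: NaBH4, MeOH–THF, 0 °C
Reagents that add atoms: none
Why: Borohydride reduction of an aryl aldehyde, which the aryl silyl ether tolerates for the short time needed in the cold.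

Step 7
Reactants: 11 [4-(TBSO)-3-methoxyphenyl]methanol
Product: 12 4-(TBSO)-3-methoxybenzyl bromide
Conditions: PPh3, CBr4, CH2Cl2, 0 °C; short silica plug, use at once
Reagents that add atoms: carbon tetrabromide, BrC(Br)(Br)Br
Why: Appel bromination, in which bromide displaces the alkoxyphosphonium ion under neutral conditions and so avoids the acid that would ionise this electron-rich benzylic system.

Step 8
Reactants: 8 2-[4-(TBSO)-3,5-dimethoxyphenyl]-1,3-dithiane; 5 (5R)-5-[(1R,2S,5R)-menthyloxy]furan-2(5H)-one; 12 4-(TBSO)-3-methoxybenzyl bromide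
Product: 15 all-trans adduct (3R,4R,5R)-3-[4-(TBSO)-3-methoxybenzyl]-4-{2-[4-(TBSO)-3,5-dimethoxyphenyl]-1,3-dithian-2-yl}-5-[(1R,2S,5R)-menthyloxy]dihydrofuran-2(3H)-one, via lithiated dithiane 13 (not isolated), via lithium enolate 14 (not isolated)
Conditions: n-BuLi (0.95 equiv per 8), THF, −78 °C; then 5, −78 °C; then 12, DMPU, −78 → 20 °C; aq NH4Cl
Reagents that add atoms: none
Why: n-BuLi removes the benzylic proton of 8 to give the sulfur-stabilised carbanion 13, which adds 1,4 (Michael addition) to C4 of butenolide 5 on the face opposite the C5 menthyloxy group; the lithium lactone enolate 14 so formed is then alkylated at C3 by SN2 displacement on bromide 12, on the face opposite the new dithianyl group. The closest known reaction type is the tandem conjugate addition–enolate alkylation of lithiated aryl dithioacetals with 5-alkoxyfuran-2(5H)-ones, as used for dibenzylbutyrolactone lignans. No ring is closed. C8 (lactone C4) is controlled by the acetal stereocentre C5 and C8' (lactone C3) by C8, so the all-trans (3R,4R,5R) adduct should result. The step needs 1,4- over 1,2-addition, secured by the soft aryl-stabilised dithiane anion in THF at −78 °C, and complete C-benzylation rather than O-alkylation or protonation, secured by the reactive benzylic bromide and DMPU activation of the lithium enolate. Keeping n-BuLi just below one equivalent per dithiane leaves no free base to attack the aryl silyl ethers or the acetal proton of 5.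

Step 9
Reactants: 15 all-trans adduct
Product: 16 (2R,3R)-2-[4-(TBSO)-3-methoxybenzyl]-3-{2-[4-(TBSO)-3,5-dimethoxyphenyl]-1,3-dithian-2-yl}butane-1,4-diol
Conditions: LiAlH4, THF, 0 °C; H2O then aq NaOH work-up
Reagents that add atoms: none
Why: Hydride reduction of the acylal-type lactone, in which the ring opens after the first hydride, the hemiacetal expels menthoxide and both unmasked aldehydes are reduced, so that the carbonyl and acetal carbons become the two CH2OH groups while C8, C8', the dithiane and the aryl silyl ethers should survive the short exposure at 0 °C.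

Step 10
Reactants: 16 (2R,3R)-diol
Product: 17 (3R,4R)-3-[4-(TBSO)-3-methoxybenzyl]-4-{2-[4-(TBSO)-3,5-dimethoxyphenyl]-1,3-dithian-2-yl}oxolane
Conditions: PPh3, DIAD, THF, 0 → 20 °C
Reagents that add atoms: none
Why: Mitsunobu cyclodehydration, in which one primary hydroxyl is activated as its alkoxyphosphonium ion and displaced 5-exo-tet by the other; either hydroxyl may be activated because both modes give the same oxolane and neither carbinol carbon is stereogenic.

Step 11
Reactants: 17 oxolane dithiane
Product: 18 [(3R,4R)-4-(4-TBSO-3-methoxybenzyl)oxolan-3-yl][4-(TBSO)-3,5-dimethoxyphenyl]methanone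
Conditions: MeI (excess), CaCO3, MeCN–H2O 9:1, 45 °C
Reagents that add atoms: water, O
Why: Alkylative dithioacetal hydrolysis, in which S-methylation creates a sulfonium leaving group and the aryl-stabilised thionium ion is trapped by water, while CaCO3 keeps the medium neutral so that the silyl ethers and the already trans (thermodynamically preferred) C8 centre next to the new ketone persist.

Step 12
Reactants: 18 aryl ketone
Product: 19 (S)-[(3R,4R)-4-(4-TBSO-3-methoxybenzyl)oxolan-3-yl][4-(TBSO)-3,5-dimethoxyphenyl]methanol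
Conditions: (R)-2-methyl-CBS-oxazaborolidine (0.2 equiv), BH3·SMe2, THF, −20 → 0 °C, slow addition of 18; MeOH quench
Reagents that add atoms: none
Why: Corey–Bakshi–Shibata reduction, in which the ketone binds the catalyst boron with its aryl group as the large substituent and the (R) catalyst should deliver hydride from the coordinated borane to the Re face of the carbonyl (O > aryl > C8), setting C7 as (S) by reagent control.

Step 13
Reactants: 19 bis-silyl carbinol
Product: 20 target, 4-[(S)-hydroxy{(3R,4R)-4-[(4-hydroxy-3-methoxyphenyl)methyl]oxolan-3-yl}methyl]-2,6-dimethoxyphenol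
Conditions: Bu4NF, AcOH, THF, 0 °C
Reagents that add atoms: none
Why: Fluoride-driven cleavage of both aryl silyl ethers through formation of the strong Si–F bond, buffered with acetic acid so that the liberated para-hydroxybenzylic carbinol is not pushed toward a quinone methide, with no stereocentre involved.

Compound list
1 | furfural (furan-2-carbaldehyde) | O=Cc1ccco1 | starting material
2 | furfural endoperoxide, 2,3,7-trioxabicyclo[2.2.1]hept-5-ene-1-carbaldehyde (racemic, not isolated) | O=CC12OOC(C=C1)O2 | intermediate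
3 | 5-hydroxyfuran-2(5H)-one (racemic lactol) | O=C1C=CC(O)O1 | intermediate
4 | (−)-menthol, (1R,2S,5R)-5-methyl-2-(propan-2-yl)cyclohexan-1-ol | CC(C)[C@@H]1CC[C@@H](C)C[C@H]1O | starting material
5 | (5R)-5-[(1R,2S,5R)-menthyloxy]furan-2(5H)-one | O=C1C=C[C@@H](O1)O[C@H]1[C@H](C(C)C)CC[C@@H](C)C1 | intermediate
6 | syringaldehyde (4-hydroxy-3,5-dimethoxybenzaldehyde) | COc1cc(C=O)cc(OC)c1O | starting material
7 | 4-(tert-butyldimethylsilyloxy)-3,5-dimethoxybenzaldehyde | COc1cc(C=O)cc(OC)c1O[Si](C)(C)C(C)(C)C | intermediate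
8 | 2-[4-(tert-butyldimethylsilyloxy)-3,5-dimethoxyphenyl]-1,3-dithiane | C1CSC(SC1)c1cc(OC)c(O[Si](C)(C)C(C)(C)C)c(OC)c1 | intermediate
9 | vanillin (4-hydroxy-3-methoxybenzaldehyde) | COc1cc(C=O)ccc1O | starting material
10 | 4-(tert-butyldimethylsilyloxy)-3-methoxybenzaldehyde | COc1cc(C=O)ccc1O[Si](C)(C)C(C)(C)C | intermediate
11 | [4-(tert-butyldimethylsilyloxy)-3-methoxyphenyl]methanol | COc1cc(CO)ccc1O[Si](C)(C)C(C)(C)C | intermediate
12 | 4-(tert-butyldimethylsilyloxy)-3-methoxybenzyl bromide | BrCc1ccc(O[Si](C)(C)C(C)(C)C)c(OC)c1 | intermediate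
13 | 2-lithio-2-[4-(tert-butyldimethylsilyloxy)-3,5-dimethoxyphenyl]-1,3-dithiane (not isolated) | [Li]C1(SCCCS1)c1cc(OC)c(O[Si](C)(C)C(C)(C)C)c(OC)c1 | intermediate
14 | lithium (4R,5R)-4-{2-[4-(TBSO)-3,5-dimethoxyphenyl]-1,3-dithian-2-yl}-5-[(1R,2S,5R)-menthyloxy]-4,5-dihydrofuran-2-olate (not isolated) | [Li]OC1=C[C@@H](C2(SCCCS2)c2cc(OC)c(O[Si](C)(C)C(C)(C)C)c(OC)c2)[C@H](O[C@H]2[C@H](C(C)C)CC[C@@H](C)C2)O1 | intermediate
15 | (3R,4R,5R)-3-[4-(TBSO)-3-methoxybenzyl]-4-{2-[4-(TBSO)-3,5-dimethoxyphenyl]-1,3-dithian-2-yl}-5-[(1R,2S,5R)-menthyloxy]dihydrofuran-2(3H)-one (all-trans) | O=C1O[C@@H](O[C@H]2[C@H](C(C)C)CC[C@@H](C)C2)[C@H](C2(SCCCS2)c2cc(OC)c(O[Si](C)(C)C(C)(C)C)c(OC)c2)[C@H]1Cc1ccc(O[Si](C)(C)C(C)(C)C)c(OC)c1 | intermediate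
16 | (2R,3R)-2-[4-(TBSO)-3-methoxybenzyl]-3-{2-[4-(TBSO)-3,5-dimethoxyphenyl]-1,3-dithian-2-yl}butane-1,4-diol | OC[C@H](Cc1ccc(O[Si](C)(C)C(C)(C)C)c(OC)c1)[C@H](CO)C1(SCCCS1)c1cc(OC)c(O[Si](C)(C)C(C)(C)C)c(OC)c1 | intermediate
17 | (3R,4R)-3-[4-(TBSO)-3-methoxybenzyl]-4-{2-[4-(TBSO)-3,5-dimethoxyphenyl]-1,3-dithian-2-yl}oxolane | COc1cc(C[C@H]2COC[C@@H]2C3(SCCCS3)c4cc(OC)c(O[Si](C)(C)C(C)(C)C)c(OC)c4)ccc1O[Si](C)(C)C(C)(C)C | intermediate
18 | [(3R,4R)-4-(4-TBSO-3-methoxybenzyl)oxolan-3-yl][4-(TBSO)-3,5-dimethoxyphenyl]methanone | COc1cc(C[C@H]2COC[C@@H]2C(=O)c3cc(OC)c(O[Si](C)(C)C(C)(C)C)c(OC)c3)ccc1O[Si](C)(C)C(C)(C)C | intermediate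
19 | (S)-[(3R,4R)-4-(4-TBSO-3-methoxybenzyl)oxolan-3-yl][4-(TBSO)-3,5-dimethoxyphenyl]methanol | COc1cc(C[C@H]2COC[C@@H]2[C@H](O)c3cc(OC)c(O[Si](C)(C)C(C)(C)C)c(OC)c3)ccc1O[Si](C)(C)C(C)(C)C | intermediate
20 | 4-[(S)-hydroxy{(3R,4R)-4-[(4-hydroxy-3-methoxyphenyl)methyl]oxolan-3-yl}methyl]-2,6-dimethoxyphenol | COc1cc(C[C@H]2COC[C@@H]2[C@H](O)c2cc(OC)c(O)c(OC)c2)ccc1O | target

Total step count: 13 steps.
Longest linear sequence: 9 steps (9 → 10 → 11 → 12 → 15 → 16 → 17 → 18 → 19 → 20; steps 5 to 13).

Steps most likely to fail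

Step 8. The conjugate addition may be incomplete or revert on warming, and benzylation of the hindered enolate may be slow, so that protonated Michael adduct accumulates while the labile bromide is lost by ionisation. The fallback runs the two bond formations in separate operations. It sets out from 5 and 8: only the conjugate addition is carried out (n-BuLi, THF, −78 °C) and quenched with aq NH4Cl to isolate (4R,5R)-4-{2-[4-(TBSO)-3,5-dimethoxyphenyl]-1,3-dithian-2-yl}-5-[(1R,2S,5R)-menthyloxy]dihydrofuran-2(3H)-one F1. Its enolate is then regenerated with LiN(iPr)2 in THF at −78 °C and alkylated with freshly prepared 12 in the presence of DMPU, again anti to the dithianyl group, which returns to the route at 15.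

Step 12. Facial selectivity may be poor, because the catalyst has to override the bias of the neighbouring C8 centre and the electron-rich, α-branched aryl ketone reacts slowly, so uncatalysed borane reduction can compete. The fallback replaces reagent control by reduction, separation and recycling. It sets out from 18, which is reduced with NaBH4 in MeOH–THF at 0 °C, and the two carbinol epimers are separated by chromatography. The (7S) epimer is 19, where the route is rejoined. The unwanted epimer, (R)-[(3R,4R)-4-(4-TBSO-3-methoxybenzyl)oxolan-3-yl][4-(TBSO)-3,5-dimethoxyphenyl]methanol F2, is oxidised back to 18 with MnO2 in CH2Cl2 and passed through the reduction again.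

Step 11. Hydrolysis of the hindered, fully substituted dithioketal may stall, leaving S-methylated material that does not collapse to the ketone. The fallback activates sulfur by oxidation and not by alkylation. It sets out from 17, which is oxidised at one sulfur with mCPBA (1 equiv, CH2Cl2, −78 °C) to 2-[4-(TBSO)-3,5-dimethoxyphenyl]-2-[(3R,4R)-4-(4-TBSO-3-methoxybenzyl)oxolan-3-yl]-1,3-dithiane 1-oxide F3 (mixture at sulfur and at the dithiane carbon). Brief treatment with dilute HCl in aqueous THF at 20 °C should then expel the sulfoxide sulfur as a sulfenic acid and hydrolyse the thionium ion, which returns to the route at 18.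

Further compounds
F1 | step 8 | (4R,5R)-4-{2-[4-(TBSO)-3,5-dimethoxyphenyl]-1,3-dithian-2-yl}-5-[(1R,2S,5R)-menthyloxy]dihydrofuran-2(3H)-one | O=C1C[C@@H](C2(SCCCS2)c2cc(OC)c(O[Si](C)(C)C(C)(C)C)c(OC)c2)[C@H](O[C@H]2[C@H](C(C)C)CC[C@@H](C)C2)O1
F2 | step 12 | (R)-[(3R,4R)-4-(4-TBSO-3-methoxybenzyl)oxolan-3-yl][4-(TBSO)-3,5-dimethoxyphenyl]methanol | COc1cc(C[C@H]2COC[C@@H]2[C@@H](O)c3cc(OC)c(O[Si](C)(C)C(C)(C)C)c(OC)c3)ccc1O[Si](C)(C)C(C)(C)C
F3 | step 11 | 2-[4-(TBSO)-3,5-dimethoxyphenyl]-2-[(3R,4R)-4-(4-TBSO-3-methoxybenzyl)oxolan-3-yl]-1,3-dithiane 1-oxide | COc1cc(C[C@H]2COC[C@@H]2C3(SCCCS3=O)c4cc(OC)c(O[Si](C)(C)C(C)(C)C)c(OC)c4)ccc1O[Si](C)(C)C(C)(C)C
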